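A direct plan would form C9=C10 by an aldol condensation. The ring A ketone A1 (ring A is the β end ring, C1–C6), a 4-silyloxybutan-2-one carrying the silylated hydroxycyclogeranyl group on C1, would be enolised and added to the C27 polyenal A2; the aldol would be acetylated and eliminated, and O19 would be acylated at the end. A1 would come from the cyclogeranyl sulfone A3 and 3-silyloxypropanal. Its weakest steps would be:
- the kinetic enolisation of A1, which must occur at C9 although the C7 hydrogens are α to the carbonyl and allylic, and which gives an enolate with a β-silyloxy leaving group;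
- the acetate elimination, which alone would have to fix the C9=C10 geometry under a base that can also expel O19;
- the sulfone addition, oxidation and desulfonylation, three steps for one C–C bond.

The new route would treat the C7H2–C8(=O) unit as the hydrate of a C7≡C8 alkyne and let the C19 dodecenoate, which sits on C9 next to C8, deliver the oxygen. The skeleton would be built as a 7,8-didehydro carotenoid: a ring A enyne is coupled with 4-bromofuran-2(5H)-one, whose lactone ring fixes the C9=C10 geometry and distinguishes C19 from C11; Wittig opening of the derived lactol with a C25 ylide frees O19 for acylation. A gold-catalysed, ester-assisted hydration would then create the keto ester array in the last step, so no β-oxygenated enolate, no elimination at C9=C10 and no sulfone sequence would be needed.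

Key step: step 18

Remark: carotenoid numbering is used for all fragments (ring B is the ε end ring, C1'–C6'; TBS = tert-butyldimethylsilyl); (R)-α-ionone is assumed to be bought as the single enantiomer and 4-bromofuran-2(5H)-one as a catalogue compound.

Step 1
Reactants: 1 (4R,6R)-4-hydroxy-2,2,6-trimethylcyclohexan-1-one (actinol)
Product: 2 (4R,6R)-4-(TBSO)-2,2,6-trimethylcyclohexan-1-one
Conditions: TBSCl, imidazole, DMF, rt
Reagents that add atoms: tert-butyldimethylsilyl chloride, CC(C)(C)[Si](C)(C)Cl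
Why: Imidazole-promoted silylation of the secondary alcohol protects the future C3 hydroxyl and leaves its R configuration untouched.

Step 2
Reactants: 2 (4R,6R)-4-(TBSO)-2,2,6-trimethylcyclohexan-1-one
Product: 3 (4R,6R)-4-(TBSO)-1-ethynyl-2,2,6-trimethylcyclohexan-1-ol (C1 epimer mixture)
Conditions: HC≡CMgBr (2 equiv), THF, 0 °C to rt; aq. NH4Cl
Reagents that add atoms: ethynylmagnesium bromide, C#C[Mg]Br
Why: 1,2-Addition of the small alkynyl Grignard reagent to the hindered ketone brings in C7 and C8; the new carbinol centre forms as a mixture that step 3 removes.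

Step 3
Reactants: 3 (4R,6R)-4-(TBSO)-1-ethynyl-2,2,6-trimethylcyclohexan-1-ol
Product: 5 (4R)-4-(TBSO)-1-ethynyl-2,6,6-trimethylcyclohex-1-ene, via dichlorophosphate 4 (not isolated)
Conditions: POCl3 (3 equiv), pyridine, 90 °C
Reagents that add atoms: none
Why: Elimination of the tertiary propargylic dichlorophosphate (POCl3–pyridine dehydration) can only take the single β-hydrogen on the methyl-bearing ring carbon, which gives the tetrasubstituted C5=C6 alkene and erases both the carbinol centre and the actinol methine centre on purpose.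

Step 4
Reactants: 5 (4R)-4-(TBSO)-1-ethynyl-2,6,6-trimethylcyclohex-1-ene; 6 4-bromofuran-2(5H)-one
Product: 7 4-{[(4R)-4-(TBSO)-2,6,6-trimethylcyclohex-1-en-1-yl]ethynyl}furan-2(5H)-one
Conditions: PdCl2(PPh3)2 (3 mol %), CuI (5 mol %), iPr2NEt, THF, rt
Reagents that add atoms: none
Why: Sonogashira coupling of the terminal alkyne with the vinylogous acyl bromide forms C8–C9, and the butenolide ring holds C19 (ring CH2O) cis and C8 trans to C11 (lactone carbonyl), which is the C9=C10 geometry of the target.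

Step 5
Reactants: 7 4-{[(4R)-4-(TBSO)-2,6,6-trimethylcyclohex-1-en-1-yl]ethynyl}furan-2(5H)-one
Product: 8 4-{[(4R)-4-(TBSO)-2,6,6-trimethylcyclohex-1-en-1-yl]ethynyl}-2,5-dihydrofuran-2-ol (anomer mixture)
Conditions: iBu2AlH (1.1 equiv), CH2Cl2, −78 °C; aq. potassium sodium tartrate
Reagents that add atoms: none
Why: 1,2-Reduction of the lactone by one equivalent of iBu2AlH stops at the aluminium hemiacetal at −78 °C and gives the lactol, a masked (Z)-4-hydroxy-enal with C11 at the aldehyde level and C19 at the alcohol level; the non-acidic work-up avoids dehydration to a furan.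

Step 6
Reactants: 9 (R)-α-ionone
Product: 10 ethyl (2E,4E)-3-methyl-5-[(1R)-2,6,6-trimethylcyclohex-2-en-1-yl]penta-2,4-dienoate
Conditions: triethyl phosphonoacetate (1.2 equiv), NaH (1.1 equiv), THF, 0 °C to rt; chromatography
Reagents that add atoms: triethyl phosphonoacetate, CCOC(=O)CP(=O)(OCC)OCC
Why: Horner–Wadsworth–Emmons olefination of the methyl ketone gives mainly the 2E ester (the 2Z isomer is removed on silica), and the weakly basic phosphonate anion, used without excess NaH, should not deprotonate the doubly allylic C6' hydrogen, so the bought R centre is kept.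

Step 7
Reactants: 10 ethyl (2E,4E)-3-methyl-5-[(1R)-2,6,6-trimethylcyclohex-2-en-1-yl]penta-2,4-dienoate
Product: 11 ethyl (2E,4E)-3-methyl-5-[(1R)-2,6,6-trimethyl-4-oxocyclohex-2-en-1-yl]penta-2,4-dienoate
Conditions: t-BuOOH (70 % aq, 5 equiv), Rh2(C6H10NO)4 (dirhodium tetrakis(caprolactamate), 1 mol %), 1,2-dichloroethane, 40 °C
Reagents that add atoms: tert-butyl hydroperoxide, CC(C)(C)OO
Why: Dirhodium-catalysed allylic oxidation with t-BuOOH converts the ring allylic CH2 (C3') into the enone, and the base-free medium avoids epimerisation at the now γ-acidic C6'.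

Step 8
Reactants: 11 ethyl (2E,4E)-3-methyl-5-[(1R)-2,6,6-trimethyl-4-oxocyclohex-2-en-1-yl]penta-2,4-dienoate
Product: 12 ethyl (2E,4E)-5-[(1R,4R)-4-hydroxy-2,6,6-trimethylcyclohex-2-en-1-yl]-3-methylpenta-2,4-dienoate
Conditions: (S)-1-methyl-3,3-diphenyltetrahydro-1H,3H-pyrrolo[1,2-c][1,3,2]oxazaborole (0.5 equiv), catecholborane (1.5 equiv), toluene, −78 °C
Reagents that add atoms: none
Why: Corey–Bakshi–Shibata reduction adds hydride to the enone carbonyl under reagent control (alkenyl side as the large group) and sets C3' as R, trans to the side chain at C6'.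

Step 9
Reactants: 12 ethyl (2E,4E)-5-[(1R,4R)-4-hydroxy-2,6,6-trimethylcyclohex-2-en-1-yl]-3-methylpenta-2,4-dienoate
Product: 13 ethyl (2E,4E)-5-[(1R,4R)-4-(TBSO)-2,6,6-trimethylcyclohex-2-en-1-yl]-3-methylpenta-2,4-dienoate
Conditions: TBSCl, imidazole, DMF, rt
Reagents that add atoms: tert-butyldimethylsilyl chloride, CC(C)(C)[Si](C)(C)Cl
Why: Silylation of the allylic secondary alcohol with retention protects O3' from ionisation, oxidation and acylation until step 17.

Step 10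
Reactants: 13 ethyl (2E,4E)-5-[(1R,4R)-4-(TBSO)-2,6,6-trimethylcyclohex-2-en-1-yl]-3-methylpenta-2,4-dienoate
Product: 14 (2E,4E)-5-[(1R,4R)-4-(TBSO)-2,6,6-trimethylcyclohex-2-en-1-yl]-3-methylpenta-2,4-dien-1-ol
Conditions: iBu2AlH (2.5 equiv), CH2Cl2, −78 °C; aq. potassium sodium tartrate
Reagents that add atoms: none
Why: iBu2AlH gives clean 1,2-reduction of the dienoate to the primary dienol and leaves the silyl ether alone.

Step 11
Reactants: 14 (2E,4E)-5-[(1R,4R)-4-(TBSO)-2,6,6-trimethylcyclohex-2-en-1-yl]-3-methylpenta-2,4-dien-1-ol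
Product: 16 {(2E,4E)-5-[(1R,4R)-4-(TBSO)-2,6,6-trimethylcyclohex-2-en-1-yl]-3-methylpenta-2,4-dien-1-yl}triphenylphosphonium bromide, via allylic bromide 15 (not isolated)
Conditions: CBr4 (1.1 equiv), PPh3 (1.1 equiv), CH2Cl2, −20 °C; then PPh3 (1.5 equiv), rt
Reagents that add atoms: carbon tetrabromide, BrC(Br)(Br)Br; triphenylphosphine, c1ccc(cc1)P(c1ccccc1)c1ccccc1
Why: Appel bromination under neutral conditions followed by SN2 quaternisation of PPh3 in the same flask gives the allylic phosphonium salt without acid that would ionise the allylic silyl ether.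

Step 12
Reactants: 16 {(2E,4E)-5-[(1R,4R)-4-(TBSO)-2,6,6-trimethylcyclohex-2-en-1-yl]-3-methylpenta-2,4-dien-1-yl}triphenylphosphonium bromide; 17 (2E,4E,6E)-2,7-dimethylocta-2,4,6-trienedial
Product: 19 (2E,4E,6E,8E,10E,12E)-13-[(1R,4R)-4-(TBSO)-2,6,6-trimethylcyclohex-2-en-1-yl]-2,7,11-trimethyltrideca-2,4,6,8,10,12-hexaenal, via phosphorus ylide 18 (not isolated)
Conditions: 17 (2 equiv), NaOMe, MeOH/CH2Cl2, 0 °C to rt; then I2 (1 mol %), CH2Cl2, daylight
Reagents that add atoms: none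
Why: Wittig olefination of the excess dialdehyde by the semi-stabilised allylic ylide forms C11'=C12' on one aldehyde only, and iodine-catalysed equilibration converts the Z isomer into the all-E aldehyde.

Step 13
Reactants: 19 (2E,4E,6E,8E,10E,12E)-13-[(1R,4R)-4-(TBSO)-2,6,6-trimethylcyclohex-2-en-1-yl]-2,7,11-trimethyltrideca-2,4,6,8,10,12-hexaenal
Product: 20 (2E,4E,6E,8E,10E,12E)-13-[(1R,4R)-4-(TBSO)-2,6,6-trimethylcyclohex-2-en-1-yl]-2,7,11-trimethyltrideca-2,4,6,8,10,12-hexaen-1-ol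
Conditions: NaBH4, MeOH/THF, 0 °C
Reagents that add atoms: none
Why: NaBH4 reduces the polyenal by 1,2-addition to the primary allylic alcohol and touches neither the polyene nor the silyl ether.

Step 14
Reactants: 20 (2E,4E,6E,8E,10E,12E)-13-[(1R,4R)-4-(TBSO)-2,6,6-trimethylcyclohex-2-en-1-yl]-2,7,11-trimethyltrideca-2,4,6,8,10,12-hexaen-1-ol
Product: 22 {(2E,4E,6E,8E,10E,12E)-13-[(1R,4R)-4-(TBSO)-2,6,6-trimethylcyclohex-2-en-1-yl]-2,7,11-trimethyltrideca-2,4,6,8,10,12-hexaen-1-yl}triphenylphosphonium bromide, via pentaenyl bromide 21 (not isolated)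
Conditions: CBr4 (1.1 equiv), PPh3 (1.1 equiv), CH2Cl2, −30 °C, dark; then PPh3 (1.5 equiv), −30 °C to rt
Reagents that add atoms: carbon tetrabromide, BrC(Br)(Br)Br; triphenylphosphine, c1ccc(cc1)P(c1ccccc1)c1ccccc1
Why: Appel bromination at low temperature gives the labile pentaenyl bromide, which PPh3 quaternises at once at the primary C12 (SN2) to the C25 Wittig salt under neutral conditions.

Step 15
Reactants: 22 {(2E,4E,6E,8E,10E,12E)-13-[(1R,4R)-4-(TBSO)-2,6,6-trimethylcyclohex-2-en-1-yl]-2,7,11-trimethyltrideca-2,4,6,8,10,12-hexaen-1-yl}triphenylphosphonium bromide; 8 4-{[(4R)-4-(TBSO)-2,6,6-trimethylcyclohex-1-en-1-yl]ethynyl}-2,5-dihydrofuran-2-ol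
Product: 24 (3R,3'R,6'R)-3,3'-bis(TBSO)-7,8-didehydro-β,ε-caroten-19-ol (all-trans chain; C8 trans to C11), via phosphorus ylide 23 (not isolated)
Conditions: 22, NaN(SiMe3)2 (1.0 equiv), THF, −78 °C; then 8 (1.3 equiv, as its sodium lactolate from NaN(SiMe3)2), −78 to 0 °C; then EtOAc, 60 °C, dark
Reagents that add atoms: none
Why: The sodium lactolate opens to the (Z)-4-oxido-enal, whose aldehyde is olefinated by the polyenyl ylide (Wittig reaction on a lactol) to form C11=C12 and set O19 free as the only unprotected hydroxyl; the hindered 11Z isomer is isomerised thermally, and iodine is avoided so that the C9=C10 geometry taken from the butenolide is not equilibrated.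

Step 16
Reactants: 24 (3R,3'R,6'R)-3,3'-bis(TBSO)-7,8-didehydro-β,ε-caroten-19-ol; 25 (2E)-dodec-2-enoic acid
Product: 26 (3R,3'R,6'R)-3,3'-bis(TBSO)-7,8-didehydro-β,ε-caroten-19-yl (2E)-dodec-2-enoate
Conditions: 25 (1.2 equiv), N,N'-diisopropylcarbodiimide, 4-(dimethylamino)pyridine (0.1 equiv), CH2Cl2, 0 °C
Reagents that add atoms: none
Why: Steglich esterification acylates the single free hydroxyl, the primary allylic O19, with the free 2-enoic acid under conditions that do not deconjugate the 2E double bond.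

Step 17
Reactants: 26 (3R,3'R,6'R)-3,3'-bis(TBSO)-7,8-didehydro-β,ε-caroten-19-yl (2E)-dodec-2-enoate
Product: 27 (3R,3'R,6'R)-3,3'-dihydroxy-7,8-didehydro-β,ε-caroten-19-yl (2E)-dodec-2-enoate
Conditions: HF·pyridine, pyridine, THF, 0 °C to rt
Reagents that add atoms: none
Why: Pyridine-buffered HF·pyridine cleaves both secondary silyl ethers by fluoride attack at silicon, and the ester, the alkyne and the polyene are inert to it, so the sensitive keto ester array does not yet exist when fluoride is used.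

Step 18
Reactants: 27 (3R,3'R,6'R)-3,3'-dihydroxy-7,8-didehydro-β,ε-caroten-19-yl (2E)-dodec-2-enoate
Product: 28 (3R,3'R,6'R,all-E)-3,3'-dihydroxy-8-oxo-7,8-dihydro-β,ε-caroten-19-yl (2E)-dodec-2-enoate (siphonein, CNP0415260.1)
Conditions: (Ph3P)AuN(SO2CF3)2 (5 mol %), H2O (10 equiv), THF, 20 °C, dark
Reagents that add atoms: water, O
Why: Proposed new method: the monovalent gold cation activates C7≡C8, the carbonyl oxygen of the C19 dodecenoate adds to C8 anti to gold to give a transient 1,3-dioxinium vinyl-gold species, water adds to its acyloxonium carbon, the C8 enol oxygen leaves so that the acyl group returns to O19, and protodeauration at C7 with ketonisation at the α-carbon gives C7H2–C8=O while the ring A alkene stays at C5=C6. The closest known reaction type is the neighbouring-ester-assisted gold-catalysed hydration of propargylic and homopropargylic carboxylates to acyloxy ketones, not yet shown for an alkyne flanked by two alkenes with the ester on an allylic carbon of a polyene. The only ring closed is the transient six-membered dioxinium (6-exo-dig), which is opened again in the same step. No stereocentre is formed, and the C9=C10 geometry set by the butenolide in step 4 lies outside the reacting π-bond. The step needs oxygen at C8 and not at C7, which the tether secures because C7 could be reached only by a 7-endo closure, and it needs the alkyne to react before the polyene, which rests on the alkynophilicity of cationic gold and on the intramolecular nucleophile. Loss of the activated ester from C19 as a polyenyl cation should be held back because the dioxinium ring keeps the C19–O bond close to the nodal plane of the C9=C10 π-system and excess water opens the ring quickly.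

**Compound list**

1 | (4R,6R)-4-hydroxy-2,2,6-trimethylcyclohexan-1-one (actinol) | O=C1C(C)(C)C[C@H](O)C[C@H]1C | starting material
2 | (4R,6R)-4-(tert-butyldimethylsilyloxy)-2,2,6-trimethylcyclohexan-1-one | O=C1C(C)(C)C[C@H](O[Si](C)(C)C(C)(C)C)C[C@H]1C | intermediate
3 | (4R,6R)-4-(tert-butyldimethylsilyloxy)-1-ethynyl-2,2,6-trimethylcyclohexan-1-ol, mixture at C1 | C#CC1(O)C(C)(C)C[C@H](O[Si](C)(C)C(C)(C)C)C[C@H]1C | intermediate
4 | (4R,6R)-4-(tert-butyldimethylsilyloxy)-1-ethynyl-2,2,6-trimethylcyclohexyl phosphorodichloridate, mixture at C1 | C#CC1(OP(=O)(Cl)Cl)C(C)(C)C[C@H](O[Si](C)(C)C(C)(C)C)C[C@H]1C | intermediate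
5 | (4R)-4-(tert-butyldimethylsilyloxy)-1-ethynyl-2,6,6-trimethylcyclohex-1-ene | C#CC1=C(C)C[C@@H](O[Si](C)(C)C(C)(C)C)CC1(C)C | intermediate
6 | 4-bromofuran-2(5H)-one | O=C1C=C(Br)CO1 | starting material
7 | 4-{[(4R)-4-(tert-butyldimethylsilyloxy)-2,6,6-trimethylcyclohex-1-en-1-yl]ethynyl}furan-2(5H)-one | O=C1C=C(C#CC2=C(C)C[C@@H](O[Si](C)(C)C(C)(C)C)CC2(C)C)CO1 | intermediate
8 | 4-{[(4R)-4-(tert-butyldimethylsilyloxy)-2,6,6-trimethylcyclohex-1-en-1-yl]ethynyl}-2,5-dihydrofuran-2-ol, anomer mixture | OC1C=C(C#CC2=C(C)C[C@@H](O[Si](C)(C)C(C)(C)C)CC2(C)C)CO1 | intermediate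
9 | (R)-α-ionone, (3E)-4-[(1R)-2,6,6-trimethylcyclohex-2-en-1-yl]but-3-en-2-one | CC(=O)/C=C/[C@H]1C(C)=CCCC1(C)C | starting material
10 | ethyl (2E,4E)-3-methyl-5-[(1R)-2,6,6-trimethylcyclohex-2-en-1-yl]penta-2,4-dienoate | CCOC(=O)/C=C(C)/C=C/[C@H]1C(C)=CCCC1(C)C | intermediate
11 | ethyl (2E,4E)-3-methyl-5-[(1R)-2,6,6-trimethyl-4-oxocyclohex-2-en-1-yl]penta-2,4-dienoate | CCOC(=O)/C=C(C)/C=C/[C@H]1C(C)=CC(=O)CC1(C)C | intermediate
12 | ethyl (2E,4E)-5-[(1R,4R)-4-hydroxy-2,6,6-trimethylcyclohex-2-en-1-yl]-3-methylpenta-2,4-dienoate | CCOC(=O)/C=C(C)/C=C/[C@H]1C(C)=C[C@H](O)CC1(C)C | intermediate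
13 | ethyl (2E,4E)-5-[(1R,4R)-4-(tert-butyldimethylsilyloxy)-2,6,6-trimethylcyclohex-2-en-1-yl]-3-methylpenta-2,4-dienoate | CCOC(=O)/C=C(C)/C=C/[C@H]1C(C)=C[C@H](O[Si](C)(C)C(C)(C)C)CC1(C)C | intermediate
14 | (2E,4E)-5-[(1R,4R)-4-(tert-butyldimethylsilyloxy)-2,6,6-trimethylcyclohex-2-en-1-yl]-3-methylpenta-2,4-dien-1-ol | OC/C=C(C)/C=C/[C@H]1C(C)=C[C@H](O[Si](C)(C)C(C)(C)C)CC1(C)C | intermediate
15 | (2E,4E)-5-[(1R,4R)-4-(tert-butyldimethylsilyloxy)-2,6,6-trimethylcyclohex-2-en-1-yl]-3-methylpenta-2,4-dienyl bromide | BrC/C=C(C)/C=C/[C@H]1C(C)=C[C@H](O[Si](C)(C)C(C)(C)C)CC1(C)C | intermediate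
16 | {(2E,4E)-5-[(1R,4R)-4-(tert-butyldimethylsilyloxy)-2,6,6-trimethylcyclohex-2-en-1-yl]-3-methylpenta-2,4-dien-1-yl}triphenylphosphonium bromide | [Br-].c1ccccc1[P+](c1ccccc1)(c1ccccc1)C/C=C(C)/C=C/[C@H]1C(C)=C[C@H](O[Si](C)(C)C(C)(C)C)CC1(C)C | intermediate
17 | (2E,4E,6E)-2,7-dimethylocta-2,4,6-trienedial | O=C/C(C)=C/C=C/C=C(C)/C=O | starting material
18 | phosphorus ylide of 16, (2E,4E)-5-[(1R,4R)-4-(tert-butyldimethylsilyloxy)-2,6,6-trimethylcyclohex-2-en-1-yl]-3-methylpenta-2,4-dienylidene(triphenyl)phosphorane | c1ccccc1[P+](c1ccccc1)(c1ccccc1)[CH-]/C=C(C)/C=C/[C@H]1C(C)=C[C@H](O[Si](C)(C)C(C)(C)C)CC1(C)C | intermediate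
19 | (2E,4E,6E,8E,10E,12E)-13-[(1R,4R)-4-(tert-butyldimethylsilyloxy)-2,6,6-trimethylcyclohex-2-en-1-yl]-2,7,11-trimethyltrideca-2,4,6,8,10,12-hexaenal | O=C/C(C)=C/C=C/C=C(C)/C=C/C=C(C)/C=C/[C@H]1C(C)=C[C@H](O[Si](C)(C)C(C)(C)C)CC1(C)C | intermediate
20 | (2E,4E,6E,8E,10E,12E)-13-[(1R,4R)-4-(tert-butyldimethylsilyloxy)-2,6,6-trimethylcyclohex-2-en-1-yl]-2,7,11-trimethyltrideca-2,4,6,8,10,12-hexaen-1-ol | OC/C(C)=C/C=C/C=C(C)/C=C/C=C(C)/C=C/[C@H]1C(C)=C[C@H](O[Si](C)(C)C(C)(C)C)CC1(C)C | intermediate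
21 | (2E,4E,6E,8E,10E,12E)-13-[(1R,4R)-4-(tert-butyldimethylsilyloxy)-2,6,6-trimethylcyclohex-2-en-1-yl]-2,7,11-trimethyltrideca-2,4,6,8,10,12-hexaenyl bromide | BrC/C(C)=C/C=C/C=C(C)/C=C/C=C(C)/C=C/[C@H]1C(C)=C[C@H](O[Si](C)(C)C(C)(C)C)CC1(C)C | intermediate
22 | {(2E,4E,6E,8E,10E,12E)-13-[(1R,4R)-4-(tert-butyldimethylsilyloxy)-2,6,6-trimethylcyclohex-2-en-1-yl]-2,7,11-trimethyltrideca-2,4,6,8,10,12-hexaen-1-yl}triphenylphosphonium bromide | [Br-].c1ccccc1[P+](c1ccccc1)(c1ccccc1)C/C(C)=C/C=C/C=C(C)/C=C/C=C(C)/C=C/[C@H]1C(C)=C[C@H](O[Si](C)(C)C(C)(C)C)CC1(C)C | intermediate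
23 | phosphorus ylide of 22, (2E,4E,6E,8E,10E,12E)-13-[(1R,4R)-4-(tert-butyldimethylsilyloxy)-2,6,6-trimethylcyclohex-2-en-1-yl]-2,7,11-trimethyltrideca-2,4,6,8,10,12-hexaenylidene(triphenyl)phosphorane | c1ccccc1[P+](c1ccccc1)(c1ccccc1)[CH-]/C(C)=C/C=C/C=C(C)/C=C/C=C(C)/C=C/[C@H]1C(C)=C[C@H](O[Si](C)(C)C(C)(C)C)CC1(C)C | intermediate
24 | (3R,3'R,6'R)-3,3'-bis(tert-butyldimethylsilyloxy)-7,8-didehydro-β,ε-caroten-19-ol, all-trans chain with C8 trans to C11 | OC\C(=C/C=C/C(C)=C/C=C/C=C(C)/C=C/C=C(C)/C=C/[C@H]1C(C)=C[C@H](O[Si](C)(C)C(C)(C)C)CC1(C)C)C#CC1=C(C)C[C@@H](O[Si](C)(C)C(C)(C)C)CC1(C)C | intermediate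
25 | (2E)-dodec-2-enoic acid | CCCCCCCCC/C=C/C(=O)O | starting material
26 | (3R,3'R,6'R)-3,3'-bis(tert-butyldimethylsilyloxy)-7,8-didehydro-β,ε-caroten-19-yl (2E)-dodec-2-enoate | CCCCCCCCC/C=C/C(=O)OC\C(=C/C=C/C(C)=C/C=C/C=C(C)/C=C/C=C(C)/C=C/[C@H]1C(C)=C[C@H](O[Si](C)(C)C(C)(C)C)CC1(C)C)C#CC1=C(C)C[C@@H](O[Si](C)(C)C(C)(C)C)CC1(C)C | intermediate
27 | (3R,3'R,6'R)-3,3'-dihydroxy-7,8-didehydro-β,ε-caroten-19-yl (2E)-dodec-2-enoate | CCCCCCCCC/C=C/C(=O)OC\C(=C/C=C/C(C)=C/C=C/C=C(C)/C=C/C=C(C)/C=C/[C@H]1C(C)=C[C@H](O)CC1(C)C)C#CC1=C(C)C[C@@H](O)CC1(C)C | intermediate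
28 | (3R,3'R,6'R,all-E)-3,3'-dihydroxy-8-oxo-7,8-dihydro-β,ε-caroten-19-yl (2E)-dodec-2-enoate (siphonein) | CCCCCCCCC/C=C/C(=O)OC\C(=C/C=C/C(C)=C/C=C/C=C(C)/C=C/C=C(C)/C=C/[C@H]1C(C)=C[C@H](O)CC1(C)C)C(=O)CC1=C(C)C[C@@H](O)CC1(C)C | target

Total step count: 18. Longest linear sequence: 13 steps (steps 6 to 18, from 9 to 28).

Steps most likely to fail:

1. Step 18 (the labelled step). What may go wrong: heterolysis of the C19–O bond of the acyloxonium intermediate to a polyenyl cation, transfer of the acyl group to the C8 enol oxygen, or unproductive binding of gold by the polyene. The fallback uses known chemistry, sets out from 24 and comes back at 28. O19 of 24 would be silylated with (HMe2Si)2NH to the 19-dimethylsilyl ether F1. Pt2[(CH2=CHSiMe2)2O]3 (zerovalent platinum) would cyclise it by intramolecular syn-hydrosilylation in the 5-exo-dig mode to the oxasilolane F2 with silicon on C8. Tamao–Fleming oxidation (KF, KHCO3, H2O2, THF/MeOH) would give the 19-hydroxy-8-ketone F3, Steglich esterification with 25 would give the bis-silyl keto ester F4, and HF·pyridine would give 28.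

2. Step 15. What may go wrong: dehydration of the lactol to a furan, isomerisation of the open (Z)-hydroxy-enal before olefination, or proton transfer from the lactol to the ylide. The fallback sets out from 7 and comes back at 24. The lactone of 7 would be opened with Me(MeO)NH·HCl and Me3Al to the (Z)-hydroxy Weinreb amide F5, which would be silylated at once with Et3SiCl and imidazole to the triethylsilyl ether F6. iBu2AlH at −78 °C would give the (Z)-4-silyloxy-enal F7, and Wittig reaction with one equivalent of ylide 23 would give the 19-triethylsilyl ether F8. Pyridinium p-toluenesulfonate in MeOH/CH2Cl2 at 0 °C would remove the primary silyl group to give 24.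

3. Step 8. What may go wrong: poor facial selectivity if the (1R) substrate and the oxazaborolidine are a mismatched pair. The fallback sets out from 11 and comes back at 12: Luche reduction (NaBH4, CeCl3·7H2O, MeOH, −40 °C) would give 12 together with its C4 epimer F9; the two would be separated on silica, and F9 would be re-oxidised with MnO2 to 11 and recycled.

**Further compounds**

F1 | step 18 | (3R,3'R,6'R)-3,3'-bis(tert-butyldimethylsilyloxy)-19-(dimethylsilyloxy)-7,8-didehydro-β,ε-carotene | C[SiH](C)OC\C(=C/C=C/C(C)=C/C=C/C=C(C)/C=C/C=C(C)/C=C/[C@H]1C(C)=C[C@H](O[Si](C)(C)C(C)(C)C)CC1(C)C)C#CC1=C(C)C[C@@H](O[Si](C)(C)C(C)(C)C)CC1(C)C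
F2 | step 18 | cyclic siloxane of F1, a 2,2-dimethyl-1,2-oxasilolane closed between O19 and C8 (silicon on C8, exocyclic C7=C8 and C9=C10) | C[Si]1(C)OC\C(=C/C=C/C(C)=C/C=C/C=C(C)/C=C/C=C(C)/C=C/[C@H]2C(C)=C[C@H](O[Si](C)(C)C(C)(C)C)CC2(C)C)\C1=C/C3=C(C)C[C@@H](O[Si](C)(C)C(C)(C)C)CC3(C)C
F3 | step 18 | (3R,3'R,6'R,all-E)-3,3'-bis(tert-butyldimethylsilyloxy)-19-hydroxy-7,8-dihydro-β,ε-caroten-8-one | OC\C(=C/C=C/C(C)=C/C=C/C=C(C)/C=C/C=C(C)/C=C/[C@H]1C(C)=C[C@H](O[Si](C)(C)C(C)(C)C)CC1(C)C)C(=O)CC1=C(C)C[C@@H](O[Si](C)(C)C(C)(C)C)CC1(C)C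
F4 | step 18 | (3R,3'R,6'R,all-E)-3,3'-bis(tert-butyldimethylsilyloxy)-8-oxo-7,8-dihydro-β,ε-caroten-19-yl (2E)-dodec-2-enoate | CCCCCCCCC/C=C/C(=O)OC\C(=C/C=C/C(C)=C/C=C/C=C(C)/C=C/C=C(C)/C=C/[C@H]1C(C)=C[C@H](O[Si](C)(C)C(C)(C)C)CC1(C)C)C(=O)CC1=C(C)C[C@@H](O[Si](C)(C)C(C)(C)C)CC1(C)C
F5 | step 15 | (2Z)-4-hydroxy-N-methoxy-N-methyl-3-{[(4R)-4-(tert-butyldimethylsilyloxy)-2,6,6-trimethylcyclohex-1-en-1-yl]ethynyl}but-2-enamide | CON(C)C(=O)/C=C(\CO)C#CC1=C(C)C[C@@H](O[Si](C)(C)C(C)(C)C)CC1(C)C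
F6 | step 15 | (2Z)-N-methoxy-N-methyl-4-(triethylsilyloxy)-3-{[(4R)-4-(tert-butyldimethylsilyloxy)-2,6,6-trimethylcyclohex-1-en-1-yl]ethynyl}but-2-enamide | CON(C)C(=O)/C=C(\CO[Si](CC)(CC)CC)C#CC1=C(C)C[C@@H](O[Si](C)(C)C(C)(C)C)CC1(C)C
F7 | step 15 | (2Z)-4-(triethylsilyloxy)-3-{[(4R)-4-(tert-butyldimethylsilyloxy)-2,6,6-trimethylcyclohex-1-en-1-yl]ethynyl}but-2-enal | O=C/C=C(\CO[Si](CC)(CC)CC)C#CC1=C(C)C[C@@H](O[Si](C)(C)C(C)(C)C)CC1(C)C
F8 | step 15 | (3R,3'R,6'R)-3,3'-bis(tert-butyldimethylsilyloxy)-19-(triethylsilyloxy)-7,8-didehydro-β,ε-carotene | CC[Si](CC)(CC)OC\C(=C/C=C/C(C)=C/C=C/C=C(C)/C=C/C=C(C)/C=C/[C@H]1C(C)=C[C@H](O[Si](C)(C)C(C)(C)C)CC1(C)C)C#CC1=C(C)C[C@@H](O[Si](C)(C)C(C)(C)C)CC1(C)C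
F9 | step 8 | ethyl (2E,4E)-5-[(1R,4S)-4-hydroxy-2,6,6-trimethylcyclohex-2-en-1-yl]-3-methylpenta-2,4-dienoate | CCOC(=O)/C=C(C)/C=C/[C@H]1C(C)=C[C@@H](O)CC1(C)C
A1 | direct plan | 1-[(4R)-4-(tert-butyldimethylsilyloxy)-2,6,6-trimethylcyclohex-1-en-1-yl]-4-(triethylsilyloxy)butan-2-one | O=C(CCO[Si](CC)(CC)CC)CC1=C(C)C[C@@H](O[Si](C)(C)C(C)(C)C)CC1(C)C
A2 | direct plan | (2E,4E,6E,8E,10E,12E,14E)-4,9,13-trimethyl-15-[(1R,4R)-4-(tert-butyldimethylsilyloxy)-2,6,6-trimethylcyclohex-2-en-1-yl]pentadeca-2,4,6,8,10,12,14-heptaenal | O=C/C=C/C(C)=C/C=C/C=C(C)/C=C/C=C(C)/C=C/[C@H]1C(C)=C[C@H](O[Si](C)(C)C(C)(C)C)CC1(C)C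
A3 | direct plan | (4R)-4-(tert-butyldimethylsilyloxy)-2,6,6-trimethyl-1-[(phenylsulfonyl)methyl]cyclohex-1-ene | O=S(=O)(CC1=C(C)C[C@@H](O[Si](C)(C)C(C)(C)C)CC1(C)C)c1ccccc1
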